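The excess comes first.

| flask | left-handed substrate | right-handed substrate | partner | free catalyst | racemization catalyst | remark | time |
|---|---|---|---|---|---|---|---|
| Sunday's | 0.50 M | 0.50 M | 2 M | 0.50 mM | 0.50 mM | run made earlier |  |
| Thursday's | 0.50 M | 0.50 M | 2 M | 0.75 mM | 0.50 mM | run made earlier |  |
| flask | 0.50 M | 0.50 M | 2.00 M | 1.0 mM | 0.50 mM |  | 6.0 h |

| run | time / h | left-handed product / % | right-handed product / % |
|---|---|---|---|
| Sunday's | 0.417 | 4.4 | 2.2 |
| Sunday's | 1.00 | 7.6 | 3.8 |
| Sunday's | 2.00 | 11.4 | 6.6 |
| Sunday's | 3.00 | 13.5 | 7.8 |
| Sunday's | 4.00 | 14.6 | 8.5 |
| Sunday's | 6.00 | 15.9 | 9.3 |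
| Sunday's | 8.00 | 16.2 | 9.2 |
| Thursday's | 0.417 | 6.4 | 2.9 |
| Thursday's | 1.00 | 10.9 | 6.1 |
| Thursday's | 2.00 | 15.7 | 9.4 |
| Thursday's | 3.00 | 19.7 | 10.8 |
| Thursday's | 4.00 | 19.1 | 11.1 |
| Thursday's | 6.00 | 22.0 | 12.3 |
| Thursday's | 8.00 | 21.7 | 13.1 |

(each reading ± 0.5 percentage points)

- left-handed product and right-handed product together, in percent of the left-handed substrate and right-handed substrate charged together, at 6.0 h
- excess of left-handed product over right-handed product in the product at 6.0 h
- whether the exchange between left-handed substrate and right-handed substrate keeps pace with the reaction: how far the product's excess at 6.0 h gets from its value without exchange to its value with instant exchange (above 80% keeps pace, below 20% hardly takes part, else lags behind)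

- free catalyst is single-handed; left-handed substrate and right-handed substrate are mirror images of each other, charged as a racemate, each of them at the stated concentration
- an excess is the difference of the two amounts in percent of their sum
- an excess is below zero if the other one leads

Sunday's first reading shows an excess of 33.3%, but a difference over so small a sum carries a scatter of 11 percentage points, so the early readings say little alone. The left-handed product readings of both runs sum to 199% and the right-handed ones to 113%, and the mean excess M, their difference over their total, which weights each reading by its size, is 27.5%.

With instant exchange the substrates stay racemic and the product excess stays at its start, so M is that start and the bound from above. With no exchange, plain kinetic resolution, the substrate excess grows along the run. Replacing its curve by its mean, half the final value, turns a start e into E = e/(1 + (1 − e·e)c/(2(1 − c))) at conversion c. The readings at 3.00 h stand near the weighted mean conversion, 25.9%, so M then implies a start of 32.0%, which falls to 23.9% at the forecast's conversion: the bound from below. Thursday's last reading stands at a conversion of 34.8%, less than the forecast's 43%, and its excess carries a scatter of 2 points, so that reading does not place the flask within this bracket.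

The forecast gives 43% and 25%, higher than 23.9% and lower than 27.5%, with the verdict lags behind, adding that “the data discriminate this only weakly”.

The flask gives 42.7% and 26.7%, and the exchange keeps pace, at 89% of the way.

    partner + free catalyst + left-handed substrate → free catalyst + left-handed product (k = 0.0720 M⁻² s⁻¹)
    partner + free catalyst + right-handed substrate → free catalyst + right-handed product (k = 0.0410 M⁻² s⁻¹)
    left-handed substrate + racemization catalyst ⇌ right-handed substrate + racemization catalyst, rate k3*[racemization catalyst]*[left-handed substrate] forward; the back reaction follows from the equilibrium constant (k = 1.70 M⁻¹ s⁻¹)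
    partner ⇌ dormant form (K = 0.190, k = 5.50 × 10⁻⁵ s⁻¹)
    partner + free catalyst → spent catalyst (k = 9.60 × 10⁻⁵ M⁻¹ s⁻¹)

At 6.00 h the flask's excess of right-handed over left-handed substrate stands at 0.0664%. With M as the start, the no-exchange end at the flask's conversion is 20.5%, and the flask gets 88.6% of the way from there to M. The neighbour with 1.70 mM of free catalyst reaches 60.6% with an excess of 26.2%; its no-exchange end is 16.1%, so it gets 88.6% of the way.

The data were computed for substances that don't exist.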